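## Structural features

Selaginellin U (18) is an achiral, fully unsaturated polyphenol (C34H24O4) built on one benzene ring, ring A. Ring A carries four contiguous substituents: a methyl group at C1, a (4-hydroxyphenyl)ethynyl group at C6, the exocyclic carbon C7 at C5 and a 4-hydroxyphenyl ring at C4; only C2 and C3 bear hydrogen. C7 is the centre of a fuchsone (aurin-type) unit: it is doubly bonded to a cyclohexa-2,5-dienone ring and singly bonded to ring A and to a second 4-hydroxyphenyl ring, and these two C7 rings exchange roles by a proton shift. The target has no stereocentre; the only stereocentres in the plan are three adjacent sp3 carbons (C4, C5, C6) of the cyclohexene intermediates, and they are erased on aromatisation. The fragile groups are the electrophilic quinone methide, the three free phenols, and the diarylalkyne, which sits ortho to C7 and can be attacked by a cation or an alkoxide at C7. The real difficulty is the ordered 1,2,3,4-substitution of ring A with three bulky carbon groups in a row, which is awkward to reach by stepwise substitution of an existing arene. The key step uses the fact that C4 (aryl) and C5 (bearing the C7 carbonyl carbon) are the β- and α-carbons of a chalcone, while C6–C1–C2–C3 is a 2-methylbuta-1,3-diene with oxygen on its C6 terminus. A [4+2] union therefore places all four substituents in the right order on sp3 or alkene carbons and leaves a C6 oxygen that later becomes the handle for the alkyne.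

## Logic of the disconnections

18 to 16 (through 17). No skeletal bond is cut: the exocyclic C7=C π bond is traded for a C7–OH bond and the four phenolic O–H bonds for O–CH3 bonds. The cut is placed here because the quinone methide and the free phenols are the only groups of 18 that cannot be carried through organometallic and palladium chemistry. The gain is a neutral, lipophilic precursor with one tertiary alcohol and four inert ethers. The forward step must cleave all four O–CH3 bonds and remove the C7 hydroxyl without the C7 cation being captured by the C6 alkyne.

16 to 13 and 14 (through 15). The C7–C(aryl) bond to one of the two identical anisyl groups is cut. Since both groups are the same, either cut leads to one diaryl ketone, with C7 at the ketone level where it is a natural electrophile. This removes the only fully substituted sp3 carbon and makes the step convergent. Forward, a carbanion must add 1,2 to a ketone with two ortho substituents, and the alkoxide formed must not add to the neighbouring triple bond.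

13 to 11 and 12. The C6–C(sp) bond is cut, the standard place to disconnect an arylalkyne. The whole arylethynyl arm leaves as a terminal alkyne and C6 is revealed as an oxygen-bearing carbon. Forward, oxidative addition must occur at a C–O bond with two ortho substituents; the ortho carbonyl group should help.

11 to 10. Only the O–S bond is cut, exposing a phenol whose oxygen is traceable to the ring-forming step. The demand is sulfonylation of a hindered, hydrogen-bonded hydroxyl.

10 to 9 to 8 to 7. No skeletal bond is cut. Ring A is taken back from arene to cyclohexene by formally returning two hydrogens, the C6 carbonyl is taken back to a secondary alcohol, and the alcohol to its silyl ether. This exposes the retron of a [4+2] cycloaddition: a cyclohexene with oxygen at C6 next to an acyl-bearing C5 and an aryl-bearing C4. The gain is that the crowded tetrasubstituted arene is replaced by a ring whose substituents sit on sp3 or alkene carbons. Forward, the C6 oxygen must be fixed as a carbonyl before any dehydrogenation, since 1,4-loss of water or silanol would aromatise the ring without oxygen. The silyl ether must also be cleaved without retro-aldol opening of the ring.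

7 to 2 and 6. The C3–C4 and C5–C6 bonds are cut together, which dissolves ring A into a four-carbon and a two-carbon partner and removes three stereocentres. The cut is made here because one partner already holds the C4 aryl group and the complete C5–C7 aroyl unit in the correct 1,2-relationship, and the other holds the methyl group and the C6 oxygen. Forward, only regiochemistry matters: the oxygen-bearing terminus must join the acyl-bearing carbon.

2 to 1, and 6 to 3 and 4 (through 5). In 2 the O–Si bond is cut and a γ-hydrogen is restored; in 6 the Cα=Cβ bond is cut back to an aldehyde and a methyl ketone. Both partners then come in one step each from commodity chemicals. The forward steps must give the (1E) geometry in 2 and the (E) geometry in 6, which are the normally favoured outcomes.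

## Other disconnections considered

Alternative 1: The cut is at C6–C(sp) and C5–C7, made in one operation on a ring A that is aromatic from the start. Forward, fluoride would release the aryne A2 (3-chloro-6-methylbenzyne, the C5–C6 aryne) from the ortho-silylaryl triflate A3 (3-chloro-6-methyl-2-(trimethylsilyl)phenyl trifluoromethanesulfonate). The copper acetylide A4 ([(4-methoxyphenyl)ethynyl]copper, made from 12) would add across it, and the C5 arylcopper would be acylated by 4-methoxybenzoyl chloride A5 to give the chloro ketone A1 ([6-chloro-2-[(4-methoxyphenyl)ethynyl]-3-methylphenyl](4-methoxyphenyl)methanone). Suzuki coupling of the C4–Cl bond of A1 with (4-methoxyphenyl)boronic acid A6 would then meet the chosen route at 13.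
- In its favour: two of the three crowded carbon substituents arrive in one step. The inductive pull of chlorine should direct the carbon nucleophile to C6 and leave copper at C5, which is the required sense. No stereocentres are made and discarded, and there is no redox adjustment.
- Against it here: A3 would itself need several steps from a simple phenol. C6 is the aryne carbon next to the methyl group, so sterics oppose the electronic preference. The acid chloride A5 could acylate A4 directly, so order and timing of addition are critical. The remaining C4–Cl bond is a di-ortho-substituted aryl chloride that must be coupled in the presence of a diarylalkyne.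
- Comparison: on structure the alternative is the better fit, because ring A never leaves the aromatic level. On step economy it is at least the equal of the chosen plan once A3 is in hand, and it shares the last two steps. Mechanistically it rests on a three-component carbocupration–acylation near the edge of established scope, with regiochemistry balanced between two opposing effects. The chosen [4+2] step uses two one-step building blocks and a preference dominated by one strong donor.

Alternative 2: The cut removes three ring bonds of ring A at once (C5–C6, C1–C2, C3–C4), with C7 already carrying both anisyl groups. Forward, the ether-tethered 1,6-diyne A8 (1,1',1''-[3-(but-2-yn-1-yloxy)prop-1-yne-1,3,3-triyl]tris(4-methoxybenzene)) would be cyclotrimerised with acetylene A9 on a rhodium catalyst such as RhCl(PPh3)3. This would give the dihydroisobenzofuran A7 (1,1,7-tris(4-methoxyphenyl)-4-methyl-1,3-dihydroisobenzofuran), in which C2 and C3 come from A9.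
- In its favour: the tether fixes the substitution pattern completely, so there is no regiochemical question. The crowded C7 centre is made beforehand by acetylide addition to an unhindered diaryl ketone, which avoids the aryl addition to a di-ortho-substituted ketone that the chosen plan needs; on this point the alternative is the better. A8 should be available in two steps from 12, a commercial diaryl ketone and a butynyl halide.
- Against it here: C6 emerges bearing a CH2–O carbon, not an alkyne. The cyclic benzylic ether would have to be oxidised at that CH2 in competition with the ring A methyl group and three electron-rich rings, opened at the lactol stage, homologated to a terminal alkyne and arylated. The C7–O bond of A7 is a trityl-like ether that ionises easily, and a gem-diaryl lactol is expected to resist opening.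
- Comparison: the overall step count is similar. The ring-forming step is mechanistically cleaner than an intermolecular cycloaddition of a weak dienophile. But A7 holds the wrong functional group at C6, whereas the C6 oxygen delivered by the chosen key step becomes the alkyne in two standard steps.

Alternative 3: The cut is at C1–C2 and C4–C5, a three-plus-three carbon union that gives ring A directly as an arene. Forward, the 1,3-bis(silyl enol ether) A11 (1-methoxy-1,3-bis(trimethylsilyloxy)penta-1,3-diene), a dianion equivalent of a β-keto ester, would condense with the 3-oxo acetal A12 (3,3-dimethoxy-1-(4-methoxyphenyl)propan-1-one) under TiCl4. The terminal carbon of A11 attacks the acetal carbon (C1–C2), the central carbon attacks the aryl ketone (C4–C5), and aromatising elimination gives the salicylate A10 (methyl 2-hydroxy-6-(4-methoxyphenyl)-3-methylbenzoate).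
- In its favour: ring A forms at the aromatic level with no stereocentres and no redox steps. A10 carries the same C6 hydroxyl handle as 10, so triflation and Sonogashira coupling with 12 follow as in the chosen plan. C7 is an ester, so both C7 aryl groups could be introduced with two equivalents of 15. The estimated count is one or two steps lower, and on redox and step economy this alternative is the better.
- Against it here: A11 is moisture-sensitive and takes two steps to make, and cyclocondensations of this type are generally moderate in efficiency. The regiochemistry depends on TiCl4 discriminating between the acetal and a deactivated para-methoxyaryl ketone; reversal would put the aryl group on the wrong ring carbon. The double addition to a di-ortho-substituted benzoate passes through 13 anyway, so nothing is gained at the hindered C7 centre.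
- Comparison: both plans reach a C5-acyl, C6-oxygenated ring A and share the endgame, and the alternative is the equal of the chosen plan in the C6 handle. The chosen [4+2] step has a more secure regiochemical basis and uses two air-stable one-step partners, but it pays with three steps of deprotection, oxidation and dehydrogenation that the alternative does not need.

Key step: step 3

Remark: ring A is numbered C1 (methyl), C2-H, C3-H, C4 (aryl), C5 (bearing C7), C6 (alkynyl). The target has no stereocentre, and the chiral intermediates 5 and 7–9 are racemic, with one enantiomer written for 7–9.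

## Route

Step 1
Reactants: 1 (E)-2-methylbut-2-enal (tiglic aldehyde)
Product: 2 (1E)-1-(tert-butyldimethylsilyloxy)-2-methylbuta-1,3-diene
Conditions: TBSOTf, Et3N, Et2O, 0 °C → rt
Reagents that add atoms: tert-butyldimethylsilyl trifluoromethanesulfonate, CC(C)(C)[Si](C)(C)OS(=O)(=O)C(F)(F)F
Why: O-Silylation of the aldehyde gives a silyloxocarbenium ion whose γ-methyl proton is removed by Et3N (silyl dienol ether formation by vinylogous enolisation). The favoured s-trans conformer of the enal should lead to the (1E) geometry needed for a reactive s-cis diene; any (1Z) isomer is a spectator.

Step 2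
Reactants: 3 4-methoxybenzaldehyde; 4 4-methoxyacetophenone
Product: 6 (E)-4,4'-dimethoxychalcone [(2E)-1,3-bis(4-methoxyphenyl)prop-2-en-1-one], via aldol adduct 5 (not isolated)
Conditions: NaOH (20 mol%, aq.), EtOH, rt
Reagents that add atoms: none
Why: Claisen–Schmidt condensation: the acetophenone enolate adds to the non-enolisable aldehyde, and E1cB loss of water from 5 gives the thermodynamically preferred (E)-enone, which is expected to crystallise from the alcohol.

Step 3
Reactants: 2 (1E)-1-(tert-butyldimethylsilyloxy)-2-methylbuta-1,3-diene; 6 (E)-4,4'-dimethoxychalcone
Product: 7 rac-[(1R,2R,6S)-2-{[tert-butyl(dimethyl)silyl]oxy}-6-(4-methoxyphenyl)-3-methylcyclohex-3-en-1-yl](4-methoxyphenyl)methanone (endo adduct: silyloxy cis to aroyl; aryl trans to aroyl)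
Conditions: Me2AlCl (1.2 equiv), 2 (2 equiv), CH2Cl2, −78 → −20 °C; aq. KNaC4H4O6 work-up
Reagents that add atoms: none
Why: Me2AlCl binds the carbonyl oxygen of 6 and lowers its LUMO, so that the electron-rich diene 2, in its s-cis conformation, adds across the Cα=Cβ bond in a normal-electron-demand [4+2] cycloaddition that is concerted but strongly asynchronous, the C3–C4 bond (diene CH2 terminus to the aryl-bearing β-carbon) running ahead of the C5–C6 bond (silyloxy terminus to the α-carbon). At the polar limit the same two bonds arise stepwise, by vinylogous Mukaiyama–Michael addition followed by aldol-type capture of the silyloxocarbenium ion by the aluminium enolate. The closest known reaction type is the Lewis-acid-promoted Diels–Alder reaction of 1-silyloxybuta-1,3-dienes with acyclic enones. Ring A is closed as a cyclohexene by suprafacial [4+2] cycloaddition; in the stepwise limit the closure is a 6-(enolexo)-exo-trig attack of the enolate carbon C5 on the oxocarbenium carbon C6, the breaking C=O π bond lying outside the ring. Of the three new stereocentres, C4 and C5 are set trans by the (E) geometry of 6, which a suprafacial addition retains, and C6 is set cis to the aroyl group at C5 by the endo orientation of the aluminium-bound carbonyl together with the (1E) geometry of 2; the adduct is racemic and all three centres are erased in step 6, so no diastereocontrol is needed. The one selectivity that matters is regiochemical: the silyloxy-bearing terminus must bond to Cα. It is secured by the 1-silyloxy group, which makes the remote CH2 terminus the most nucleophilic carbon of 2 (largest HOMO coefficient) and pairs it with the β-carbon of the activated enone (largest LUMO coefficient); this outweighs the weaker, opposing bias of the 2-methyl group, and the Lewis acid sharpens the polarisation. The TBS ether is chosen over smaller silyl groups so that the dienol ether survives the promoter.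

Step 4
Reactants: 7 rac-[(1R,2R,6S)-2-{[tert-butyl(dimethyl)silyl]oxy}-6-(4-methoxyphenyl)-3-methylcyclohex-3-en-1-yl](4-methoxyphenyl)methanone
Product: 8 rac-[(1R,2R,6S)-2-hydroxy-6-(4-methoxyphenyl)-3-methylcyclohex-3-en-1-yl](4-methoxyphenyl)methanone
Conditions: HF·pyridine, pyridine, THF, 0 °C → rt
Reagents that add atoms: none
Why: Fluoride-induced Si–O cleavage under buffered, mildly acidic conditions. Basic fluoride is avoided because the product is a cyclic aldol that could suffer retro-aldol ring opening or E1cB loss of the C6 oxygen; no stereocentre is touched.

Step 5
Reactants: 8 rac-[(1R,2R,6S)-2-hydroxy-6-(4-methoxyphenyl)-3-methylcyclohex-3-en-1-yl](4-methoxyphenyl)methanone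
Product: 9 rac-(5S,6R)-6-(4-methoxybenzoyl)-5-(4-methoxyphenyl)-2-methylcyclohex-2-en-1-one (trans; in equilibrium with its enol forms)
Conditions: Dess–Martin periodinane (1.3 equiv), CH2Cl2, 0 °C → rt
Reagents that add atoms: none
Why: Dess–Martin oxidation of the secondary allylic alcohol should stop at the 1,3-diketone and involves no C–H abstraction on the ring, so the C6 oxygen is fixed as a carbonyl before any dehydrogenation. The C6 centre of 9 (C5 of ring A) becomes epimerisable, which is of no consequence.

Step 6
Reactants: 9 rac-(5S,6R)-6-(4-methoxybenzoyl)-5-(4-methoxyphenyl)-2-methylcyclohex-2-en-1-one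
Product: 10 [2-hydroxy-6-(4-methoxyphenyl)-3-methylphenyl](4-methoxyphenyl)methanone
Conditions: DDQ (1.1 equiv), 1,4-dioxane, rt → 60 °C
Reagents that add atoms: none
Why: The ring enol of 9 is a cyclohexa-1,3-dienol; DDQ abstracts hydride from the C4–H bond (benzylic and conjugated with the dienol), and loss of the C3 proton gives the phenol (dehydrogenative aromatisation of a 2-acylcyclohexenone). Both remaining stereocentres are erased, and the hydrogen bond to the ortho aroyl group should protect the phenol from further oxidation.

Step 7
Reactants: 10 [2-hydroxy-6-(4-methoxyphenyl)-3-methylphenyl](4-methoxyphenyl)methanone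
Product: 11 2-(4-methoxybenzoyl)-3-(4-methoxyphenyl)-6-methylphenyl trifluoromethanesulfonate
Conditions: Tf2O, pyridine, CH2Cl2, 0 °C → rt
Reagents that add atoms: trifluoromethanesulfonic anhydride, O=S(=O)(OS(=O)(=O)C(F)(F)F)C(F)(F)F
Why: O-Sulfonylation of the phenol; the small, highly electrophilic anhydride should reach even this hindered, hydrogen-bonded hydroxyl. The resulting aryl triflate is activated for oxidative addition by the ortho carbonyl group.

Step 8
Reactants: 11 2-(4-methoxybenzoyl)-3-(4-methoxyphenyl)-6-methylphenyl trifluoromethanesulfonate; 12 4-ethynylanisole (1-ethynyl-4-methoxybenzene)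
Product: 13 (4-methoxyphenyl){6-(4-methoxyphenyl)-2-[(4-methoxyphenyl)ethynyl]-3-methylphenyl}methanone
Conditions: PdCl2(PPh3)2 (5 mol%), CuI (10 mol%), Et3N, DMF, 70 °C
Reagents that add atoms: none
Why: Sonogashira coupling: oxidative addition of zerovalent palladium into the electron-poor C6–OTf bond, transmetallation from the copper acetylide formed from 12, CuI and Et3N, then reductive elimination. The ketone and the methyl ethers are inert.

Step 9
Reactants: 13 (4-methoxyphenyl){6-(4-methoxyphenyl)-2-[(4-methoxyphenyl)ethynyl]-3-methylphenyl}methanone; 14 4-bromoanisole
Product: 16 bis(4-methoxyphenyl){6-(4-methoxyphenyl)-2-[(4-methoxyphenyl)ethynyl]-3-methylphenyl}methanol, via 4-methoxyphenyllithium 15 (not isolated)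
Conditions: 14, n-BuLi, THF, −78 °C; then 13, −78 → −40 °C; H2O quench at −40 °C
Reagents that add atoms: none
Why: Br/Li exchange gives 15, which adds 1,2 to the non-enolisable diaryl ketone; the linear alkynyl group leaves one flank of the carbonyl open, and a cold quench should keep the tertiary alkoxide from adding to the neighbouring alkyne. The new carbinol carbon carries two identical aryl groups and is not a stereocentre.

Step 10
Reactants: 16 bis(4-methoxyphenyl){6-(4-methoxyphenyl)-2-[(4-methoxyphenyl)ethynyl]-3-methylphenyl}methanol
Product: 18 Selaginellin U, via tetraphenolic carbinol 17 (not isolated)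
Conditions: BBr3 (10 equiv), CH2Cl2, −78 → 0 °C; then H2O, 0 °C
Reagents that add atoms: none
Why: BBr3 cleaves the four aryl methyl ethers by bromide attack at methyl and ionises the tertiary C7–O bond. On aqueous work-up the tetraphenolic carbinol 17 (the carbinol base of an aurin-type dye) should lose water spontaneously to the conjugated quinone methide; the two C7 aryl groups are equivalent, so only one product can form. Low temperature and short exposure limit attack of the C7 cation on the ortho alkyne.

## Compound list

1 | (E)-2-methylbut-2-enal (tiglic aldehyde) | C/C=C(\C)C=O | starting material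
2 | (1E)-1-(tert-butyldimethylsilyloxy)-2-methylbuta-1,3-diene | C=C/C(C)=C/O[Si](C)(C)C(C)(C)C | intermediate
3 | 4-methoxybenzaldehyde | COc1ccc(C=O)cc1 | starting material
4 | 4-methoxyacetophenone | COc1ccc(C(C)=O)cc1 | starting material
5 | rac-3-hydroxy-1,3-bis(4-methoxyphenyl)propan-1-one (aldol adduct, racemic) | COc1ccc(C(O)CC(=O)c2ccc(OC)cc2)cc1 | intermediate (not isolated)
6 | (E)-4,4'-dimethoxychalcone, (2E)-1,3-bis(4-methoxyphenyl)prop-2-en-1-one | COc1ccc(/C=C/C(=O)c2ccc(OC)cc2)cc1 | intermediate
7 | rac-[(1R,2R,6S)-2-{[tert-butyl(dimethyl)silyl]oxy}-6-(4-methoxyphenyl)-3-methylcyclohex-3-en-1-yl](4-methoxyphenyl)methanone | CC1=CC[C@H](c2ccc(OC)cc2)[C@@H](C(=O)c2ccc(OC)cc2)[C@H]1O[Si](C)(C)C(C)(C)C | intermediate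
8 | rac-[(1R,2R,6S)-2-hydroxy-6-(4-methoxyphenyl)-3-methylcyclohex-3-en-1-yl](4-methoxyphenyl)methanone | CC1=CC[C@H](c2ccc(OC)cc2)[C@@H](C(=O)c2ccc(OC)cc2)[C@H]1O | intermediate
9 | rac-(5S,6R)-6-(4-methoxybenzoyl)-5-(4-methoxyphenyl)-2-methylcyclohex-2-en-1-one (trans, enolisable) | CC1=CC[C@H](c2ccc(OC)cc2)[C@@H](C(=O)c2ccc(OC)cc2)C1=O | intermediate
10 | [2-hydroxy-6-(4-methoxyphenyl)-3-methylphenyl](4-methoxyphenyl)methanone | Cc1ccc(-c2ccc(OC)cc2)c(C(=O)c2ccc(OC)cc2)c1O | intermediate
11 | 2-(4-methoxybenzoyl)-3-(4-methoxyphenyl)-6-methylphenyl trifluoromethanesulfonate | Cc1ccc(-c2ccc(OC)cc2)c(C(=O)c2ccc(OC)cc2)c1OS(=O)(=O)C(F)(F)F | intermediate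
12 | 4-ethynylanisole (1-ethynyl-4-methoxybenzene) | COc1ccc(C#C)cc1 | starting material
13 | (4-methoxyphenyl){6-(4-methoxyphenyl)-2-[(4-methoxyphenyl)ethynyl]-3-methylphenyl}methanone | Cc1ccc(-c2ccc(OC)cc2)c(C(=O)c2ccc(OC)cc2)c1C#Cc1ccc(OC)cc1 | intermediate
14 | 4-bromoanisole | COc1ccc(Br)cc1 | starting material
15 | 4-methoxyphenyllithium | [Li]c1ccc(OC)cc1 | intermediate (not isolated)
16 | bis(4-methoxyphenyl){6-(4-methoxyphenyl)-2-[(4-methoxyphenyl)ethynyl]-3-methylphenyl}methanol | Cc1ccc(-c2ccc(OC)cc2)c(C(O)(c2ccc(OC)cc2)c2ccc(OC)cc2)c1C#Cc1ccc(OC)cc1 | intermediate
17 | 4,4'-({6-(4-hydroxyphenyl)-2-[(4-hydroxyphenyl)ethynyl]-3-methylphenyl}(hydroxy)methylene)diphenol | Cc1ccc(-c2ccc(O)cc2)c(C(O)(c2ccc(O)cc2)c2ccc(O)cc2)c1C#Cc1ccc(O)cc1 | intermediate (not isolated)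
18 | Selaginellin U, 4-[{6-(4-hydroxyphenyl)-2-[(4-hydroxyphenyl)ethynyl]-3-methylphenyl}(4-hydroxyphenyl)methylidene]cyclohexa-2,5-dien-1-one | Cc1ccc(-c2ccc(O)cc2)c(C(=C2C=CC(=O)C=C2)c2ccc(O)cc2)c1C#Cc1ccc(O)cc1 | target

## Step count and least certain steps

Total step count: 10. Longest linear sequence: 9 steps (step 2 then steps 3–10 from 3 and 4, or step 1 then steps 3–10 from 1).

Step 3 (key step).
- What may go wrong: the cycloaddition may be sluggish because the electron-rich, doubly aryl-substituted enone is a weak dienophile. In the polar, Lewis-acid-promoted regime the first-formed zwitterion may undergo silyl transfer before ring closure, leaving an open-chain vinylogous Michael product whose (E)-enal cannot cyclise. The promoter may also strip or polymerise the diene. The first recourse at the level of conditions is to heat 2 and 6 without promoter in toluene in a sealed tube.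
- Fallback (sets out from 2, returns at 9): the diaryl enone is replaced by the less hindered and more easily activated enal (E)-4-methoxycinnamaldehyde F1 (commercial). With 2 it should undergo the same regiochemical [4+2] addition (Me2AlCl, CH2Cl2, −78 °C, or heat in toluene) to give rac-(1R,2R,6S)-2-{[tert-butyl(dimethyl)silyl]oxy}-6-(4-methoxyphenyl)-3-methylcyclohex-3-ene-1-carbaldehyde F2. Addition of 15 (from 14 and n-BuLi, THF, −78 °C) would give [2-{[tert-butyl(dimethyl)silyl]oxy}-6-(4-methoxyphenyl)-3-methylcyclohex-3-en-1-yl](4-methoxyphenyl)methanol F3 as a mixture of carbinol epimers. HF·pyridine would then give [2-hydroxy-6-(4-methoxyphenyl)-3-methylcyclohex-3-en-1-yl](4-methoxyphenyl)methanol F4, and Dess–Martin periodinane (2.5 equiv) would oxidise both secondary alcohols to 9. This costs one step more than steps 3–5.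

Step 4.
- What may go wrong: fragmentation of the cyclic aldol by retro-aldol ring opening, or β-elimination of the C6 oxygen followed by aromatisation to an oxygen-free arene, if the medium becomes basic or strongly acidic.
- Fallback (sets out from 7, returns at 9): direct oxidative desilylation by Jones oxidation (CrO3, H2SO4, acetone, 0 °C). This converts the secondary silyl ether into the ketone in one operation, so the free aldol exists only fleetingly in an acidic, oxidising medium where neither retro-aldol nor E1cB pathways are favoured. No new compound is involved, and one step is saved.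

Step 8.
- What may go wrong: slow oxidative addition at the di-ortho-substituted triflate, S–O cleavage of the triflate by amine or acetylide returning 10, and oxidative homocoupling of the electron-rich alkyne 12.
- Fallback (sets out from 11 and 12, returns at 13): the copper/amine manifold is replaced by a Stille coupling. Compound 12 is lithiated (n-BuLi, THF, −78 °C) and quenched with Bu3SnCl to give tributyl[(4-methoxyphenyl)ethynyl]stannane F5, which is coupled with 11 under PdCl2(PPh3)2 and LiCl in 1,4-dioxane at 90 °C. No amine base or copper acetylide is present, which removes both the S–O cleavage and the homocoupling pathways.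

Step 9.
- What may go wrong: incomplete 1,2-addition at the shielded ketone, and attack of the lithium alkoxide on the ortho alkyne (5-exo or 6-endo) if the mixture warms before the quench.
- Fallback (sets out from 10, returns at 16): the aryl group is added before the alkyne is present. Three equivalents of 15 (the first consumed by the phenol) should add to the ketone of 10 to give 2-[hydroxybis(4-methoxyphenyl)methyl]-3-(4-methoxyphenyl)-6-methylphenol F6. Phenol-selective triflation (Tf2O, pyridine, CH2Cl2, −40 °C; the tertiary alcohol is too hindered to react) gives 2-[hydroxybis(4-methoxyphenyl)methyl]-3-(4-methoxyphenyl)-6-methylphenyl trifluoromethanesulfonate F7. Sonogashira coupling of F7 with 12 under the conditions of step 8 then gives 16 directly. The step count is unchanged.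

Step 10.
- What may go wrong: capture of the C7 cation by the ortho alkyne (cationic cyclisation toward indene- or fluorene-type skeletons), addition of HBr across the alkyne, and incomplete cleavage of the four ethers.
- Fallback (sets out from 16, returns at 18): the ethers are cleaved by SN2 attack of a thiolate at methyl instead of by a Lewis acid (NaSEt, DMF, about 120 °C), conditions under which no cation can form at C7. Acidification with AcOH then gives 17, which should lose water to 18 in the presence of a trace of acid. The price is possible thiolate addition to the alkyne at this temperature, so the reaction would be stopped as soon as the fourth ether is cleaved. No new compound is involved.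

## Further compounds

F1 | step 3 | (E)-4-methoxycinnamaldehyde, (2E)-3-(4-methoxyphenyl)prop-2-enal (commercial) | COc1ccc(/C=C/C=O)cc1
F2 | step 3 | rac-(1R,2R,6S)-2-{[tert-butyl(dimethyl)silyl]oxy}-6-(4-methoxyphenyl)-3-methylcyclohex-3-ene-1-carbaldehyde | CC1=CC[C@H](c2ccc(OC)cc2)[C@@H](C=O)[C@H]1O[Si](C)(C)C(C)(C)C
F3 | step 3 | [2-{[tert-butyl(dimethyl)silyl]oxy}-6-(4-methoxyphenyl)-3-methylcyclohex-3-en-1-yl](4-methoxyphenyl)methanol (racemic; ring configuration as in 7; carbinol carbon as a mixture of epimers) | CC1=CC[C@H](c2ccc(OC)cc2)[C@@H](C(O)c2ccc(OC)cc2)[C@H]1O[Si](C)(C)C(C)(C)C
F4 | step 3 | [2-hydroxy-6-(4-methoxyphenyl)-3-methylcyclohex-3-en-1-yl](4-methoxyphenyl)methanol (racemic; ring configuration as in 8; carbinol carbon as a mixture of epimers) | CC1=CC[C@H](c2ccc(OC)cc2)[C@@H](C(O)c2ccc(OC)cc2)[C@H]1O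
F0 | step 4 | none | none
F5 | step 8 | tributyl[(4-methoxyphenyl)ethynyl]stannane | CCCC[Sn](CCCC)(CCCC)C#Cc1ccc(OC)cc1
F6 | step 9 | 2-[hydroxybis(4-methoxyphenyl)methyl]-3-(4-methoxyphenyl)-6-methylphenol | Cc1ccc(-c2ccc(OC)cc2)c(C(O)(c2ccc(OC)cc2)c2ccc(OC)cc2)c1O
F7 | step 9 | 2-[hydroxybis(4-methoxyphenyl)methyl]-3-(4-methoxyphenyl)-6-methylphenyl trifluoromethanesulfonate | Cc1ccc(-c2ccc(OC)cc2)c(C(O)(c2ccc(OC)cc2)c2ccc(OC)cc2)c1OS(=O)(=O)C(F)(F)F
F0 | step 10 | none | none
A1 | alternative 1 | [6-chloro-2-[(4-methoxyphenyl)ethynyl]-3-methylphenyl](4-methoxyphenyl)methanone | Cc1ccc(Cl)c(C(=O)c2ccc(OC)cc2)c1C#Cc1ccc(OC)cc1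
A2 | alternative 1 | 3-chloro-6-methylbenzyne (1-chloro-4-methylcyclohexa-1,3-dien-5-yne) | CC1=CC=C(Cl)C#C1
A3 | alternative 1 | 3-chloro-6-methyl-2-(trimethylsilyl)phenyl trifluoromethanesulfonate | Cc1ccc(Cl)c([Si](C)(C)C)c1OS(=O)(=O)C(F)(F)F
A4 | alternative 1 | [(4-methoxyphenyl)ethynyl]copper | [Cu]C#Cc1ccc(OC)cc1
A5 | alternative 1 | 4-methoxybenzoyl chloride | COc1ccc(C(=O)Cl)cc1
A6 | alternative 1 | (4-methoxyphenyl)boronic acid | COc1ccc(B(O)O)cc1
A7 | alternative 2 | 1,1,7-tris(4-methoxyphenyl)-4-methyl-1,3-dihydroisobenzofuran | Cc1ccc(-c2ccc(OC)cc2)c2c1COC2(c1ccc(OC)cc1)c1ccc(OC)cc1
A8 | alternative 2 | 1,1',1''-[3-(but-2-yn-1-yloxy)prop-1-yne-1,3,3-triyl]tris(4-methoxybenzene) | CC#CCOC(C#Cc1ccc(OC)cc1)(c1ccc(OC)cc1)c1ccc(OC)cc1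
A9 | alternative 2 | acetylene (ethyne) | C#C
A10 | alternative 3 | methyl 2-hydroxy-6-(4-methoxyphenyl)-3-methylbenzoate | COC(=O)c1c(O)c(C)ccc1-c1ccc(OC)cc1
A11 | alternative 3 | 1-methoxy-1,3-bis(trimethylsilyloxy)penta-1,3-diene (double-bond geometry not defined) | CC=C(O[Si](C)(C)C)C=C(OC)O[Si](C)(C)C
A12 | alternative 3 | 3,3-dimethoxy-1-(4-methoxyphenyl)propan-1-one | COc1ccc(C(=O)CC(OC)OC)cc1
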